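**Retrosynthetic overview**
- The route rests on one feature: C7 (and likewise C20) is a benzylic CH bonded to the ring A (ring B) carbon that lies between the two phenolic C–O carbons, so it is the exocyclic carbon of an ortho-quinone methide of that ring (numbering: ring B–C1–C2(Me)–C3…C6–C7–ring A–C14–C15(Me)–C16…C19–C20–ring B).
- The 22-membered [7.7]paracyclophane is opened first at ring B–C1 (NiCl2/CrCl2 aryl iodide–aldehyde closure) and then at ring A–C14 (aryltitanium addition to an α-methyl aldehyde); both carbamates come from the benzylic alcohols so formed.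
- Both halves derive from one aryl iodide that carries C7, the 4-chlorobutyl chain and C6–C1; for the C20 half its CH2Cl end is converted to CHCl2 before the union.
- That iodide comes from a 4-substituted chroman-2-ol by Wittig extension at C5 with an (S)-methyl-branched C4–C1 ylide, MOM protection, hydrogenation and C–H borylation/iodination para to C7.
- The chroman ring is formed first and opened later; it closes in the three-component reaction of 2,6-bis(Boc-oxy)benzaldehyde, 4-chlorobutylmagnesium bromide and a chiral vinyl ether (C7–side chain, C7–C6 and O–C5 bonds). The macrocycle is the second and last ring.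

Key step: step 4

Assumption: the vinyl ether is taken to react s-trans, endo, on the face away from its phenyl group (carbinol C–H eclipsing the enol C–O bond); on this model the (1S,2R)-2-phenylcyclohexyl ether, not its (1R,2S) antipode, gives the (4R)-chroman that maps onto 7S, and if the first run shows the opposite sense the antipodal alcohol is used with no other change.

**Route**

Step 1
Reactants: 1 2,6-dihydroxybenzaldehyde
Product: 2 2,6-bis(tert-butoxycarbonyloxy)benzaldehyde
Conditions: Boc2O, DMAP (cat.), iPr2NEt (cat.), THF, 0 °C → rt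
Reagents that add atoms: di-tert-butyl dicarbonate CC(C)(C)OC(=O)OC(=O)OC(C)(C)C
Why: DMAP-catalysed O-acylation of both phenols gives the bis(aryl tert-butyl carbonate), the usual precursor type for base-triggered quinone methide formation.

Step 2
Reactants: 3 1-bromo-4-chlorobutane
Product: 4 4-chlorobutylmagnesium bromide (THF solution, titrated)
Conditions: Mg turnings, I2 (cat.), THF, 20–30 °C
Reagents that add atoms: magnesium [Mg]
Why: Grignard formation occurs at C–Br much faster than at C–Cl, and the four-carbon spacer keeps the reagent from cyclising at room temperature.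

Step 3
Reactants: 5 (1S,2R)-trans-2-phenylcyclohexan-1-ol, 6 ethyl vinyl ether
Product: 7 (1S,2R)-2-phenylcyclohexyl vinyl ether
Conditions: Hg(OAc)2 (cat.), 6 as solvent, reflux
Reagents that add atoms: none
Why: Hg(OAc)2-catalysed transetherification (vinyl exchange) driven by excess ethyl vinyl ether transfers the vinyl group to the secondary alcohol without touching its stereocentres.

Step 4
Reactants: 2 2,6-bis(tert-butoxycarbonyloxy)benzaldehyde, 4 4-chlorobutylmagnesium bromide, 7 (1S,2R)-2-phenylcyclohexyl vinyl ether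
Product: 10 tert-butyl (2R,4R)-4-(4-chlorobutyl)-2-{[(1S,2R)-2-phenylcyclohexyl]oxy}chroman-5-yl carbonate (2,4-cis), via magnesium alkoxide 8 (not isolated), via ortho-quinone methide 9 (not isolated)
Conditions: 7 (3 equiv), toluene–THF, −78 °C; 4 (1.05 equiv); → rt over 6 h
Reagents that add atoms: none
Why: Grignard 4 adds to the aldehyde of 2 at −78 °C faster than to the aryl carbonates, alkoxide 8 takes over a neighbouring Boc group, and on warming the magnesium phenoxide expels tert-butyl carbonate by 1,4-elimination to give the (E)-ortho-quinone methide 9, whose exocyclic carbon is C7. The electron-rich vinyl ether 7 then adds across the O=C–C=C7 heterodiene in an inverse-electron-demand hetero-Diels–Alder reaction, the reaction type established for Grignard-triggered quinone methides from O-Boc salicylaldehydes with chiral enol ethers. The dihydropyran ring of the chroman closes by a concerted, asynchronous, suprafacial [4+2] cycloaddition that forms C7–C6 and O–C5 in one event. C7 (chroman C4, R) is set by the auxiliary, because in the endo transition state the s-trans enol ether is open only on the face away from the phenyl group and the E geometry of 9 then places the chlorobutyl chain cis to the alkoxy group; the acetal centre C5 is set by the same endo approach and is erased in step 5. The step needs chemoselective 1,2-addition (low temperature, one equivalent of 4), trapping of 9 faster than its tautomerisation to the ortho-alkenyl phenol (excess 7) and facial control; since the auxiliary stays in 10, minor diastereomers can be removed by chromatography.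

Step 5
Reactants: 10 the chroman acetal carbonate
Product: 12 (4R)-4-(4-chlorobutyl)chromane-2,5-diol (lactol as anomer mixture), via chroman phenol 11 (not isolated)
Conditions: K2CO3 (0.2 equiv), MeOH, 0 °C → rt; then 2 M aq. HCl, THF, rt
Reagents that add atoms: water O
Why: Base-catalysed methanolysis of the aryl carbonate followed by acid hydrolysis of the mixed aryl alkyl acetal frees the lactol and returns the auxiliary alcohol, with C7 not involved.

Step 6
Reactants: 13 (R)-4-benzyl-3-propanoyl-1,3-oxazolidin-2-one, 14 allyl iodide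
Product: 16 (R)-4-benzyl-3-[(S)-2-methylpent-4-enoyl]-1,3-oxazolidin-2-one, via sodium enolate 15 (not isolated)
Conditions: NaN(SiMe3)2, THF, −78 °C; 14, −78 → −45 °C
Reagents that add atoms: none
Why: Evans alkylation, in which the chelated sodium (Z)-enolate is allylated on the face away from the benzyl group, sets the methyl-bearing centre (future C2 and C15) as S.

Step 7
Reactants: 16 the allylated imide
Product: 17 (S)-2-methylpent-4-en-1-ol
Conditions: LiBH4, MeOH (1 equiv), Et2O, 0 °C
Reagents that add atoms: none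
Why: Reductive removal of the Evans auxiliary with LiBH4 reduces the imide carbonyl selectively and without epimerisation.

Step 8
Reactants: 17 (S)-2-methylpent-4-en-1-ol
Product: 18 (S)-tert-butyldimethyl[(2-methylpent-4-en-1-yl)oxy]silane
Conditions: TBSCl, imidazole, CH2Cl2, rt
Reagents that add atoms: tert-butyldimethylsilyl chloride CC(C)(C)[Si](C)(C)Cl
Why: Standard silylation of a primary alcohol.

Step 9
Reactants: 18 the TBS ether
Product: 20 (S)-4-[(tert-butyldimethylsilyl)oxy]-3-methylbutan-1-ol, via ozonide 19 (not isolated)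
Conditions: O3, CH2Cl2, −78 °C; then NaBH4, MeOH, −78 °C → rt
Reagents that add atoms: ozone [O-][O+]=O
Why: Ozonolysis of the terminal alkene with reductive work-up removes one carbon and leaves the primary alcohol carbon that becomes C4.

Step 10
Reactants: 20 the primary alcohol
Product: 21 (S)-tert-butyl(4-iodo-2-methylbutoxy)dimethylsilane
Conditions: I2, PPh3, imidazole, CH2Cl2, 0 °C → rt
Reagents that add atoms: iodine II
Why: Appel-type iodination of a primary alcohol by SN2 displacement of the oxyphosphonium group.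

Step 11
Reactants: 21 the primary iodide
Product: 22 [(3S)-4-[(tert-butyldimethylsilyl)oxy]-3-methylbutyl]triphenylphosphonium iodide
Conditions: PPh3, iPr2NEt (cat.), MeCN, 80 °C
Reagents that add atoms: triphenylphosphine c1ccc(cc1)P(c1ccccc1)c1ccccc1
Why: SN2 quaternisation of PPh3 by an unhindered primary iodide gives the Wittig salt.

Step 12
Reactants: 12 (4R)-4-(4-chlorobutyl)chromane-2,5-diol, 22 the phosphonium iodide
Product: 24 2-[(2S,4Z,7R)-1-[(tert-butyldimethylsilyl)oxy]-11-chloro-2-methylundec-4-en-7-yl]benzene-1,3-diol, via phosphorus ylide 23 (not isolated)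
Conditions: 22 (1.6 equiv), KN(SiMe3)2 (3.6 equiv), THF, −78 → 0 °C; then 12, −78 °C → rt
Reagents that add atoms: none
Why: Lactol Wittig olefination, in which the ring-opened phenoxide aldehyde is trapped by the non-stabilised ylide, forms C5=C4 and brings in C4–C1 with the C2 methyl centre already in place; the alkene geometry is of no consequence.

Step 13
Reactants: 24 the resorcinol alkene
Product: 25 tert-butyl{[(2S,4Z,7R)-7-[2,6-bis(methoxymethoxy)phenyl]-11-chloro-2-methylundec-4-en-1-yl]oxy}dimethylsilane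
Conditions: MOMCl, iPr2NEt, CH2Cl2, 0 → 40 °C
Reagents that add atoms: chloromethyl methyl ether COCCl
Why: O-alkylation of both phenols with MOMCl under amine base, which is too weak to trigger displacement of the alkyl chloride.

Step 14
Reactants: 25 the bis-MOM alkene
Product: 26 tert-butyl{[(2S,7S)-7-[2,6-bis(methoxymethoxy)phenyl]-11-chloro-2-methylundecyl]oxy}dimethylsilane
Conditions: H2 (1 atm), Pd/C, EtOAc, rt
Reagents that add atoms: none
Why: Heterogeneous hydrogenation of the disubstituted alkene, under which the primary alkyl chloride, the MOM ethers and the TBS ether are inert.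

Step 15
Reactants: 26 the saturated bis-MOM arene
Product: 27 2-{4-[(2S,7S)-1-[(tert-butyldimethylsilyl)oxy]-11-chloro-2-methylundecan-7-yl]-3,5-bis(methoxymethoxy)phenyl}-4,4,5,5-tetramethyl-1,3,2-dioxaborolane
Conditions: [Ir(OMe)(cod)]2 (cat.), 4,4′-di-tert-butyl-2,2′-bipyridine (cat.), B2pin2, THF, 80 °C
Reagents that add atoms: bis(pinacolato)diboron CC1(C)OB(OC1(C)C)B1OC(C)(C)C(C)(C)O1
Why: Sterically controlled iridium-catalysed C–H borylation goes to the only ring C–H without an ortho substituent, the position para to C7.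

Step 16
Reactants: 27 the aryl boronate
Product: 28 tert-butyl{[(2S,7S)-11-chloro-7-[4-iodo-2,6-bis(methoxymethoxy)phenyl]-2-methylundecyl]oxy}dimethylsilane
Conditions: CuI (cat.), 1,10-phenanthroline (cat.), KI, air, MeOH–THF–H2O, 60 °C
Reagents that add atoms: potassium iodide [K+].[I-]
Why: Copper-catalysed ipso-iododeboronation places iodine only where boron was, avoiding electrophilic iodination of the activated ring positions, and the protic medium keeps chloride–iodide exchange at the alkyl chloride slow.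

Step 17
Reactants: 28 the aryl iodide
Product: 29 tert-butyl{[(2S,7S)-11-iodo-7-[4-iodo-2,6-bis(methoxymethoxy)phenyl]-2-methylundecyl]oxy}dimethylsilane
Conditions: NaI, butan-2-one, 80 °C
Reagents that add atoms: sodium iodide [Na+].[I-]
Why: Finkelstein exchange (SN2) at the primary chloride, driven by precipitation of NaCl; the aryl iodide cannot take part.

Step 18
Reactants: 29 the alkyl iodide
Product: 30 (5S,10S)-11-[(tert-butyldimethylsilyl)oxy]-5-[4-iodo-2,6-bis(methoxymethoxy)phenyl]-10-methylundecanal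
Conditions: Me3NO (anhydrous), DMSO, rt
Reagents that add atoms: trimethylamine N-oxide C[N+](C)(C)[O-]
Why: Amine N-oxide oxidation of a primary iodide (Kornblum-type), by O-alkylation of the N-oxide and elimination, gives the aldehyde at room temperature.

Step 19
Reactants: 30 the chain-end aldehyde
Product: 32 tert-butyl{[(2S,7S)-11,11-dichloro-7-[4-iodo-2,6-bis(methoxymethoxy)phenyl]-2-methylundecyl]oxy}dimethylsilane, via hydrazone 31 (not isolated)
Conditions: N2H4·H2O, 4 Å molecular sieves, MeOH–THF, rt; then CuCl2, Et3N, MeOH, 0 °C → rt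
Reagents that add atoms: copper dichloride Cl[Cu]Cl
Why: Takeda gem-dichlorination, in which the hydrazone is oxidised by CuCl2 to the diazoalkane that takes up two chlorine atoms with loss of N2, converts the aldehyde to CHCl2 under mild, nearly neutral conditions.

Step 20
Reactants: 32 the dichloride
Product: 33 (2S,7S)-11,11-dichloro-7-[4-iodo-2,6-bis(methoxymethoxy)phenyl]-2-methylundecan-1-ol
Conditions: HF·pyridine, pyridine, THF, 0 °C → rt
Reagents that add atoms: none
Why: Buffered fluoride cleavage of the primary TBS ether leaves the aryl MOM ethers and the CHCl2 group alone.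

Step 21
Reactants: 33 the primary alcohol
Product: 34 (2S,7S)-11,11-dichloro-7-[4-iodo-2,6-bis(methoxymethoxy)phenyl]-2-methylundecanal
Conditions: Dess–Martin periodinane, NaHCO3, CH2Cl2, 0 °C → rt
Reagents that add atoms: none
Why: Dess–Martin oxidation under buffered conditions gives the α-methyl aldehyde without epimerisation; it is used at once.

Step 22
Reactants: 28 the aryl iodide with the chlorobutyl chain, 34 the dichloro aldehyde
Product: 37 (1R,2S,7S)-1-{4-[(2S,7S)-1-[(tert-butyldimethylsilyl)oxy]-11-chloro-2-methylundecan-7-yl]-3,5-bis(methoxymethoxy)phenyl}-11,11-dichloro-7-[4-iodo-2,6-bis(methoxymethoxy)phenyl]-2-methylundecan-1-ol (ring A–C14 bond formed), via arylmagnesium chloride 35 (not isolated), via aryltitanium triisopropoxide 36 (not isolated)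
Conditions: 28, iPrMgCl·LiCl, THF, −15 °C; ClTi(OiPr)3, −78 °C; then 34, −78 → −30 °C
Reagents that add atoms: none
Why: Iodine–magnesium exchange, transmetalation to the aryltitanium triisopropoxide and Felkin–Anh 1,2-addition, with the aryl group attacking anti to the C16 chain past the α-hydrogen, should give the 14,15-syn (14R) alcohol, and the titanium reagent neither exchanges with the aryl iodide of 34 nor touches CHCl2.

Step 23
Reactants: 37 the C14 alcohol
Product: 39 the C14 carbamate of 37, (1R,2S,7S)-1-{4-[(2S,7S)-1-[(tert-butyldimethylsilyl)oxy]-11-chloro-2-methylundecan-7-yl]-3,5-bis(methoxymethoxy)phenyl}-11,11-dichloro-7-[4-iodo-2,6-bis(methoxymethoxy)phenyl]-2-methylundecyl carbamate, via trichloroacetyl carbamate 38 (not isolated)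
Conditions: Cl3CC(O)NCO, CH2Cl2, 0 °C; then K2CO3, MeOH, rt
Reagents that add atoms: trichloroacetyl isocyanate O=C=NC(=O)C(Cl)(Cl)Cl
Why: Carbamoylation with trichloroacetyl isocyanate followed by methanolysis of the trichloroacetyl group gives the primary carbamate, which also protects C14–OH through the next steps.

Step 24
Reactants: 39 the C14 carbamate
Product: 40 (1R,2S,7S)-1-{4-[(2S,7S)-11-chloro-1-hydroxy-2-methylundecan-7-yl]-3,5-bis(methoxymethoxy)phenyl}-11,11-dichloro-7-[4-iodo-2,6-bis(methoxymethoxy)phenyl]-2-methylundecyl carbamate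
Conditions: HF·pyridine, pyridine, THF, 0 °C → rt
Reagents that add atoms: none
Why: Buffered fluoride cleavage of the only silyl ether frees the C1 alcohol without affecting carbamate, MOM ethers or halides.

Step 25
Reactants: 40 the C1 alcohol
Product: 41 (1R,2S,7S)-1-{4-[(2S,7S)-11-chloro-2-methyl-1-oxoundecan-7-yl]-3,5-bis(methoxymethoxy)phenyl}-11,11-dichloro-7-[4-iodo-2,6-bis(methoxymethoxy)phenyl]-2-methylundecyl carbamate
Conditions: Dess–Martin periodinane, NaHCO3, CH2Cl2, 0 °C → rt
Reagents that add atoms: none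
Why: Dess–Martin oxidation of the primary alcohol tolerates the primary carbamate and gives the C1 aldehyde without epimerising C2.

Step 26
Reactants: 41 the iodo aldehyde
Product: 42 (1R,2S,7S,14R,15S,20S)-7-(4-chlorobutyl)-20-(4,4-dichlorobutyl)-1-hydroxy-2,15-dimethyl[7.7]paracyclophan-14-yl carbamate with all four ring oxygens as MOM ethers (overview numbering)
Conditions: CrCl2 (excess), NiCl2 (cat.), degassed DMF–THF, rt, slow addition to high dilution
Reagents that add atoms: none
Why: Nozaki–Hiyama–Kishi reaction, by oxidative addition of the aryl iodide to zerovalent nickel, transmetalation to trivalent chromium and intramolecular addition to the aldehyde, closes the 22-membered ring at ring B–C1, with Felkin–Anh approach anti to the C3 chain expected to favour the 1,2-syn (1R) alcohol and with the carbamate and both chloroalkyl groups inert to divalent chromium.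

Step 27
Reactants: 42 the macrocyclic C1 alcohol
Product: 44 (1R,2S,7S,14R,15S,20S)-7-(4-chlorobutyl)-20-(4,4-dichlorobutyl)-2,15-dimethyl[7.7]paracyclophane-1,14-diyl dicarbamate with all four ring oxygens as MOM ethers, via trichloroacetyl carbamate 43 (not isolated)
Conditions: Cl3CC(O)NCO (1.1 equiv), CH2Cl2, −20 °C; then K2CO3, MeOH, rt
Reagents that add atoms: trichloroacetyl isocyanate O=C=NC(=O)C(Cl)(Cl)Cl
Why: The same isocyanate carbamoylation, run cold with near-stoichiometric reagent so that the hindered alcohol reacts and the existing carbamate nitrogen does not.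

Step 28
Reactants: 44 the tetrakis-MOM dicarbamate
Product: 45 CNP0310589.1, (1R,2S,7S,14R,15S,20S)-7-(4-chlorobutyl)-20-(4,4-dichlorobutyl)-2,15-dimethyl[7.7]paracyclophane-1,14-diyl dicarbamate with four free phenols
Conditions: HCl (1.25 M in MeOH), THF, 0 °C → rt
Reagents that add atoms: none
Why: Acid-catalysed acetal exchange removes the four MOM groups as dimethoxymethane, while the benzylic carbamates, which sit meta to the ring oxygens, are not activated towards ionisation.

**Compound list**
1 | 2,6-dihydroxybenzaldehyde | O=Cc1c(O)cccc1O | starting material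
2 | 2,6-bis(tert-butoxycarbonyloxy)benzaldehyde | O=Cc1c(OC(=O)OC(C)(C)C)cccc1OC(=O)OC(C)(C)C | intermediate
3 | 1-bromo-4-chlorobutane | ClCCCCBr | starting material
4 | 4-chlorobutylmagnesium bromide | ClCCCC[Mg]Br | intermediate
5 | (1S,2R)-trans-2-phenylcyclohexan-1-ol | O[C@H]1CCCC[C@@H]1c1ccccc1 | starting material
6 | ethyl vinyl ether | CCOC=C | starting material
7 | (1S,2R)-2-phenylcyclohexyl vinyl ether | C=CO[C@H]1CCCC[C@@H]1c1ccccc1 | intermediate
8 | bromomagnesium 1-[2,6-bis(tert-butoxycarbonyloxy)phenyl]-5-chloropentan-1-olate | ClCCCCC(O[Mg]Br)c1c(OC(=O)OC(C)(C)C)cccc1OC(=O)OC(C)(C)C | intermediate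
9 | tert-butyl (6E)-6-(5-chloropentylidene)-5-oxocyclohexa-1,3-dien-1-yl carbonate (ortho-quinone methide) | ClCCCC/C=C1/C(=O)C=CC=C1OC(=O)OC(C)(C)C | intermediate
10 | tert-butyl (2R,4R)-4-(4-chlorobutyl)-2-{[(1S,2R)-2-phenylcyclohexyl]oxy}chroman-5-yl carbonate | ClCCCC[C@@H]1C[C@H](O[C@H]2CCCC[C@@H]2c2ccccc2)Oc2cccc(OC(=O)OC(C)(C)C)c12 | intermediate
11 | (2R,4R)-4-(4-chlorobutyl)-2-{[(1S,2R)-2-phenylcyclohexyl]oxy}chroman-5-ol | ClCCCC[C@@H]1C[C@H](O[C@H]2CCCC[C@@H]2c2ccccc2)Oc2cccc(O)c12 | intermediate
12 | (4R)-4-(4-chlorobutyl)chromane-2,5-diol (anomer mixture) | ClCCCC[C@@H]1CC(O)Oc2cccc(O)c12 | intermediate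
13 | (R)-4-benzyl-3-propanoyl-1,3-oxazolidin-2-one | CCC(=O)N1[C@H](Cc2ccccc2)COC1=O | starting material
14 | allyl iodide | C=CCI | starting material
15 | sodium (Z)-enolate of 13 | C/C=C(\O[Na])N1[C@H](Cc2ccccc2)COC1=O | intermediate
16 | (R)-4-benzyl-3-[(S)-2-methylpent-4-enoyl]-1,3-oxazolidin-2-one | C=CC[C@H](C)C(=O)N1[C@H](Cc2ccccc2)COC1=O | intermediate
17 | (S)-2-methylpent-4-en-1-ol | C=CC[C@H](C)CO | intermediate
18 | (S)-tert-butyldimethyl[(2-methylpent-4-en-1-yl)oxy]silane | C=CC[C@H](C)CO[Si](C)(C)C(C)(C)C | intermediate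
19 | 3-[(2S)-3-[(tert-butyldimethylsilyl)oxy]-2-methylpropyl]-1,2,4-trioxolane (ozonide) | C[C@@H](CC1OCOO1)CO[Si](C)(C)C(C)(C)C | intermediate
20 | (S)-4-[(tert-butyldimethylsilyl)oxy]-3-methylbutan-1-ol | OCC[C@H](C)CO[Si](C)(C)C(C)(C)C | intermediate
21 | (S)-tert-butyl(4-iodo-2-methylbutoxy)dimethylsilane | ICC[C@H](C)CO[Si](C)(C)C(C)(C)C | intermediate
22 | [(3S)-4-[(tert-butyldimethylsilyl)oxy]-3-methylbutyl]triphenylphosphonium iodide | C[C@@H](CC[P+](c1ccccc1)(c1ccccc1)c1ccccc1)CO[Si](C)(C)C(C)(C)C.[I-] | intermediate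
23 | [(3S)-4-[(tert-butyldimethylsilyl)oxy]-3-methylbutylidene]triphenylphosphorane | C[C@@H](CC=P(c1ccccc1)(c1ccccc1)c1ccccc1)CO[Si](C)(C)C(C)(C)C | intermediate
24 | 2-[(2S,4Z,7R)-1-[(tert-butyldimethylsilyl)oxy]-11-chloro-2-methylundec-4-en-7-yl]benzene-1,3-diol | ClCCCC[C@H](C/C=C\C[C@H](C)CO[Si](C)(C)C(C)(C)C)c1c(O)cccc1O | intermediate
25 | tert-butyl{[(2S,4Z,7R)-7-[2,6-bis(methoxymethoxy)phenyl]-11-chloro-2-methylundec-4-en-1-yl]oxy}dimethylsilane | ClCCCC[C@H](C/C=C\C[C@H](C)CO[Si](C)(C)C(C)(C)C)c1c(OCOC)cccc1OCOC | intermediate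
26 | tert-butyl{[(2S,7S)-7-[2,6-bis(methoxymethoxy)phenyl]-11-chloro-2-methylundecyl]oxy}dimethylsilane | ClCCCC[C@H](CCCC[C@H](C)CO[Si](C)(C)C(C)(C)C)c1c(OCOC)cccc1OCOC | intermediate
27 | 2-{4-[(2S,7S)-1-[(tert-butyldimethylsilyl)oxy]-11-chloro-2-methylundecan-7-yl]-3,5-bis(methoxymethoxy)phenyl}-4,4,5,5-tetramethyl-1,3,2-dioxaborolane | ClCCCC[C@H](CCCC[C@H](C)CO[Si](C)(C)C(C)(C)C)c1c(OCOC)cc(cc1OCOC)B1OC(C)(C)C(C)(C)O1 | intermediate
28 | tert-butyl{[(2S,7S)-11-chloro-7-[4-iodo-2,6-bis(methoxymethoxy)phenyl]-2-methylundecyl]oxy}dimethylsilane | ClCCCC[C@H](CCCC[C@H](C)CO[Si](C)(C)C(C)(C)C)c1c(OCOC)cc(I)cc1OCOC | intermediate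
29 | tert-butyl{[(2S,7S)-11-iodo-7-[4-iodo-2,6-bis(methoxymethoxy)phenyl]-2-methylundecyl]oxy}dimethylsilane | ICCCC[C@H](CCCC[C@H](C)CO[Si](C)(C)C(C)(C)C)c1c(OCOC)cc(I)cc1OCOC | intermediate
30 | (5S,10S)-11-[(tert-butyldimethylsilyl)oxy]-5-[4-iodo-2,6-bis(methoxymethoxy)phenyl]-10-methylundecanal | O=CCCC[C@H](CCCC[C@H](C)CO[Si](C)(C)C(C)(C)C)c1c(OCOC)cc(I)cc1OCOC | intermediate
31 | hydrazone of 30 | NN=CCCC[C@H](CCCC[C@H](C)CO[Si](C)(C)C(C)(C)C)c1c(OCOC)cc(I)cc1OCOC | intermediate
32 | tert-butyl{[(2S,7S)-11,11-dichloro-7-[4-iodo-2,6-bis(methoxymethoxy)phenyl]-2-methylundecyl]oxy}dimethylsilane | ClC(Cl)CCC[C@H](CCCC[C@H](C)CO[Si](C)(C)C(C)(C)C)c1c(OCOC)cc(I)cc1OCOC | intermediate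
33 | (2S,7S)-11,11-dichloro-7-[4-iodo-2,6-bis(methoxymethoxy)phenyl]-2-methylundecan-1-ol | ClC(Cl)CCC[C@H](CCCC[C@H](C)CO)c1c(OCOC)cc(I)cc1OCOC | intermediate
34 | (2S,7S)-11,11-dichloro-7-[4-iodo-2,6-bis(methoxymethoxy)phenyl]-2-methylundecanal | ClC(Cl)CCC[C@H](CCCC[C@H](C)C=O)c1c(OCOC)cc(I)cc1OCOC | intermediate
35 | arylmagnesium chloride–LiCl from 28 (MgCl in place of I) | ClCCCC[C@H](CCCC[C@H](C)CO[Si](C)(C)C(C)(C)C)c1c(OCOC)cc([Mg]Cl)cc1OCOC.[Li+].[Cl-] | intermediate
36 | aryltitanium triisopropoxide from 28 (Ti(OiPr)3 in place of I) | ClCCCC[C@H](CCCC[C@H](C)CO[Si](C)(C)C(C)(C)C)c1c(OCOC)cc(cc1OCOC)[Ti](OC(C)C)(OC(C)C)OC(C)C | intermediate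
37 | (1R,2S,7S)-1-{4-[(2S,7S)-1-[(tert-butyldimethylsilyl)oxy]-11-chloro-2-methylundecan-7-yl]-3,5-bis(methoxymethoxy)phenyl}-11,11-dichloro-7-[4-iodo-2,6-bis(methoxymethoxy)phenyl]-2-methylundecan-1-ol | CC(C)(C)[Si](C)(C)OC[C@@H](C)CCCC[C@@H](CCCCCl)c1c(OCOC)cc(cc1OCOC)[C@H](O)[C@@H](C)CCCC[C@@H](CCCC(Cl)Cl)c1c(OCOC)cc(I)cc1OCOC | intermediate
38 | N-(trichloroacetyl)carbamate of 37 at the C14 oxygen | CC(C)(C)[Si](C)(C)OC[C@@H](C)CCCC[C@@H](CCCCCl)c1c(OCOC)cc(cc1OCOC)[C@H](OC(=O)NC(=O)C(Cl)(Cl)Cl)[C@@H](C)CCCC[C@@H](CCCC(Cl)Cl)c1c(OCOC)cc(I)cc1OCOC | intermediate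
39 | C14 carbamate of 37 | CC(C)(C)[Si](C)(C)OC[C@@H](C)CCCC[C@@H](CCCCCl)c1c(OCOC)cc(cc1OCOC)[C@H](OC(N)=O)[C@@H](C)CCCC[C@@H](CCCC(Cl)Cl)c1c(OCOC)cc(I)cc1OCOC | intermediate
40 | C14 carbamate with free C1 primary alcohol | OC[C@@H](C)CCCC[C@@H](CCCCCl)c1c(OCOC)cc(cc1OCOC)[C@H](OC(N)=O)[C@@H](C)CCCC[C@@H](CCCC(Cl)Cl)c1c(OCOC)cc(I)cc1OCOC | intermediate
41 | C14 carbamate with C1 aldehyde (2S) | O=C[C@@H](C)CCCC[C@@H](CCCCCl)c1c(OCOC)cc(cc1OCOC)[C@H](OC(N)=O)[C@@H](C)CCCC[C@@H](CCCC(Cl)Cl)c1c(OCOC)cc(I)cc1OCOC | intermediate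
42 | (1R,2S,7S,14R,15S,20S)-7-(4-chlorobutyl)-20-(4,4-dichlorobutyl)-1-hydroxy-2,15-dimethyl[7.7]paracyclophan-14-yl carbamate, tetrakis-MOM ether | C[C@H]1CCCC[C@@H](CCCCCl)c2c(OCOC)cc(cc2OCOC)[C@H](OC(N)=O)[C@@H](C)CCCC[C@@H](CCCC(Cl)Cl)c2c(OCOC)cc(cc2OCOC)[C@@H]1O | intermediate
43 | N-(trichloroacetyl)carbamate of 42 at the C1 oxygen | C[C@H]1CCCC[C@@H](CCCCCl)c2c(OCOC)cc(cc2OCOC)[C@H](OC(N)=O)[C@@H](C)CCCC[C@@H](CCCC(Cl)Cl)c2c(OCOC)cc(cc2OCOC)[C@@H]1OC(=O)NC(=O)C(Cl)(Cl)Cl | intermediate
44 | tetrakis-MOM ether of the target dicarbamate | C[C@H]1CCCC[C@@H](CCCCCl)c2c(OCOC)cc(cc2OCOC)[C@H](OC(N)=O)[C@@H](C)CCCC[C@@H](CCCC(Cl)Cl)c2c(OCOC)cc(cc2OCOC)[C@@H]1OC(N)=O | intermediate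
45 | CNP0310589.1 | C[C@H]1CCCC[C@@H](CCCCCl)c2c(O)cc(cc2O)[C@H](OC(N)=O)[C@@H](C)CCCC[C@@H](CCCC(Cl)Cl)c2c(O)cc(cc2O)[C@@H]1OC(N)=O | target

**Step count**
Total: 28 steps. Longest linear sequence: 23 steps (13 to 45 through steps 6–28); 20 steps from aldehyde 1.

**Steps most likely to fail**

1. Step 4. The quinone methide may form as an E/Z mixture, because the carbonate oxygen left next to the methide carbon is nearly as large as the carbonyl oxygen. It may also tautomerise to the ortho-alkenyl phenol before it is trapped, and facial selectivity may be low or opposite to the model.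
Fallback: it sets out from 1 and returns at 12. Aldehyde 1 is condensed with ethyl (triphenylphosphoranylidene)acetate in N,N-diethylaniline at reflux (Wittig olefination and lactonisation) to give 5-hydroxycoumarin F1. Acylation with pivaloyl chloride, Et3N and DMAP gives 2-oxo-2H-chromen-5-yl pivalate F2. Copper-catalysed enantioselective conjugate addition of Grignard 4 (CuBr·SMe2, a Josiphos-type ferrocenyl diphosphine of the antipode that gives 4R, tBuOMe, −78 °C) gives (4R)-4-(4-chlorobutyl)-2-oxochroman-5-yl pivalate F3. Excess iBu2AlH in CH2Cl2 at −78 °C then reduces the lactone to the lactol and cleaves the pivalate, giving 12. The peri substituent may slow the conjugate addition, which is why this is the reserve.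

2. Step 26. The aryl–chromium addition may proceed with poor facial selectivity at C1 inside the forming ring, and intermolecular addition or protodeiodination may compete.
Fallback: it sets out from the C1-epimer mixture of 42 delivered by step 26 and returns at 42. Dess–Martin oxidation without base gives the macrocyclic C1 ketone F4. Reduction with BH3·SMe2 and the B-methyl oxazaborolidine (from diphenylprolinol) in THF at −20 °C puts C1 under reagent control, with the aryl group taking the large-group position; this catalyst is used as the enantiomer that returns 42 as the 1R epimer.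

3. Step 22. The Felkin–Anh bias between the methyl group and the unbranched chain at C15 may be weak, and metal–iodine scrambling with the aryl iodide of 34 may occur if transmetalation to titanium is incomplete.
Fallback: it sets out from 27 and returns at 37. Oxidative cleavage of the pinacol ester (NaIO4, NH4OAc, acetone–H2O) gives the boronic acid F5. Boron–zinc exchange with Et2Zn in toluene at 60 °C gives the aryl(ethyl)zinc F6. This adds to aldehyde 34 at −10 °C under catalyst control by a chiral amino alcohol (3-exo-morpholinoisoborneol, antipode chosen for 14R), giving 37.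

**Further compounds**
F1 | step 4 | 5-hydroxy-2H-chromen-2-one | O=C1C=Cc2c(O)cccc2O1
F2 | step 4 | 2-oxo-2H-chromen-5-yl pivalate | CC(C)(C)C(=O)Oc1cccc2OC(=O)C=Cc12
F3 | step 4 | (4R)-4-(4-chlorobutyl)-2-oxochroman-5-yl pivalate | ClCCCC[C@@H]1CC(=O)Oc2cccc(OC(=O)C(C)(C)C)c12
F4 | step 26 | macrocyclic C1 ketone of 42 | C[C@H]1CCCC[C@@H](CCCCCl)c2c(OCOC)cc(cc2OCOC)[C@H](OC(N)=O)[C@@H](C)CCCC[C@@H](CCCC(Cl)Cl)c2c(OCOC)cc(cc2OCOC)C1=O
F5 | step 22 | {4-[(2S,7S)-1-[(tert-butyldimethylsilyl)oxy]-11-chloro-2-methylundecan-7-yl]-3,5-bis(methoxymethoxy)phenyl}boronic acid | ClCCCC[C@H](CCCC[C@H](C)CO[Si](C)(C)C(C)(C)C)c1c(OCOC)cc(cc1OCOC)B(O)O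
F6 | step 22 | aryl(ethyl)zinc from F5 (ZnEt in place of B(OH)2) | ClCCCC[C@H](CCCC[C@H](C)CO[Si](C)(C)C(C)(C)C)c1c(OCOC)cc([Zn]CC)cc1OCOC
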